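## Retrosynthetic overview

1. Last ring (oxa-bridge): the C4–O8 bond is made by transannular Markovnikov hydroalkoxylation of the C3=C4 alkene (new cobalt-hydride method). Just before it, C5–OH comes from allylic hydroxylation and C2–OAc from cis-selective enone reduction and acetylation.
2. Second ring (bromotetrahydropyran): C11–O7 and C10–Br come from 6-endo bromoetherification of the tertiary C7–OH onto the prenyl alkene, done while the ring alkene is still a deactivated enone.
3. C1–C7 bond: chelation-controlled aldol of the 3-methylcyclohex-2-enone enolate with (S)-3-hydroxy-6-methylhept-5-en-2-one; C8 controls C7 and C1.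
4. C8–O: D-proline-catalysed α-oxygenation of 6-methylhept-5-en-2-one.
5. Ring order: carbocycle bought (3-methylcyclohex-2-enone), then tetrahydropyran, then the oxepane bridge of the 2-oxabicyclo[3.2.2]nonane.

Assumption: locants are bisabolane numbers (ring C1–C6 with the side chain on C1, OAc on C2, Me and O on C4, OH on C5; chain C7(Me,O)–C8(O)–C9–C10(Br)–C11(Me2,O)); the SMILES is read as 1R,2S,4R,5R,7S,8S,10S.

## Route

Step 1
Reactants: 1 6-methylhept-5-en-2-one
Product: 3 (3S)-3-hydroxy-6-methylhept-5-en-2-one, via anilinooxy ketone 2 (not isolated)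
Conditions: 1 (2 equiv), D-proline (20 mol%), PhNO (slow addition), DMSO, rt; then CuSO4·5H2O (0.3 equiv), MeOH, 0 °C
Reagents that add atoms: nitrosobenzene, O=Nc1ccccc1
Why: Proline enamine catalysis (O-selective nitroso aldol, α-aminoxylation) oxygenates the more substituted α-carbon, D-proline gives the (S) carbinol (mirror of the L-proline to (R) sense), and CuSO4 cleaves the N–O bond without touching the stereocentre.

Step 2
Reactants: 3 (3S)-3-hydroxy-6-methylhept-5-en-2-one; 4 3-methylcyclohex-2-en-1-one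
Product: 7 (6S)-6-[(2S,3S)-2,3-dihydroxy-6-methylhept-5-en-2-yl]-3-methylcyclohex-2-en-1-one, via lithium dienolate 5 (not isolated), via lithium alkoxide 6 (not isolated)
Conditions: LiN(i-Pr)2 (2.1 equiv), 4 (2.1 equiv), THF, −78 °C; then 3 (1 equiv), −78 → −50 °C; AcOH, −78 °C
Reagents that add atoms: none
Why: Chelation-controlled ketone aldol addition: the first equivalent of 5 turns 3 into alkoxide 6, whose lithium ties O8 and the C7 carbonyl into a five-ring chelate so the enolate carbon enters anti to the C9 chain (Cram-chelate, sets 7S), and the same lithium holds the enolate oxygen in a chair transition state with the chelated C8 arm axial and the ring CH2 anti to O7, which sets C1 (6S in 7).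

Step 3
Reactants: 7 (6S)-6-[(2S,3S)-2,3-dihydroxy-6-methylhept-5-en-2-yl]-3-methylcyclohex-2-en-1-one
Product: 8 (6S)-6-[(2S,3S)-2-hydroxy-6-methyl-3-(triethylsilyloxy)hept-5-en-2-yl]-3-methylcyclohex-2-en-1-one
Conditions: Et3SiCl (1.1 equiv), imidazole, DMF, 0 °C
Reagents that add atoms: chlorotriethylsilane, CC[Si](Cl)(CC)CC
Why: Silylation takes the secondary hydroxyl and leaves the tertiary one, so O8 cannot close a five-membered bromo ether in step 4 or be acetylated in step 5.

Step 4
Reactants: 8 (6S)-6-[(2S,3S)-2-hydroxy-6-methyl-3-(triethylsilyloxy)hept-5-en-2-yl]-3-methylcyclohex-2-en-1-one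
Product: 9 (6S)-6-[(2S,3S,5S)-5-bromo-2,6,6-trimethyl-3-(triethylsilyloxy)oxan-2-yl]-3-methylcyclohex-2-en-1-one
Conditions: 2,4,4,6-tetrabromocyclohexa-2,5-dien-1-one (1.2 equiv), MeNO2, −20 °C → rt
Reagents that add atoms: 2,4,4,6-tetrabromocyclohexa-2,5-dien-1-one, BrC1=CC(Br)(Br)C=C(Br)C1=O
Why: 6-endo bromoetherification (anti addition, Markovnikov opening of the bromonium at C11 by the tertiary C7–OH) touches only the prenyl alkene because the ring alkene is an enone, and the chair transition state with the cyclohexenonyl group equatorial (C7–Me axial, Br equatorial) gives the (10S) bromide.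

Step 5
Reactants: 9 (6S)-6-[(2S,3S,5S)-5-bromo-2,6,6-trimethyl-3-(triethylsilyloxy)oxan-2-yl]-3-methylcyclohex-2-en-1-one
Product: 11 (1S,6R)-6-[(2S,3S,5S)-5-bromo-2,6,6-trimethyl-3-(triethylsilyloxy)oxan-2-yl]-3-methylcyclohex-2-en-1-yl acetate, via lithium allylic alkoxide 10 (not isolated)
Conditions: LiBH(s-Bu)3 (1.2 equiv), THF, −78 °C; then Ac2O (5 equiv), DMAP (cat.), −78 → 0 °C
Reagents that add atoms: acetic anhydride, CC(=O)OC(C)=O
Why: The bulky hydride reduces the β,β-disubstituted enone 1,2 by equatorial attack, placing the new C2 oxygen axial and cis to the equatorial C1 substituent (2S), and the only alkoxide present is acetylated in the same flask.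

Step 6
Reactants: 11 (1S,6R)-6-[(2S,3S,5S)-5-bromo-2,6,6-trimethyl-3-(triethylsilyloxy)oxan-2-yl]-3-methylcyclohex-2-en-1-yl acetate
Product: 12 (1S,4R,6R)-6-[(2S,3S,5S)-5-bromo-2,6,6-trimethyl-3-(triethylsilyloxy)oxan-2-yl]-4-hydroxy-3-methylcyclohex-2-en-1-yl acetate
Conditions: SeO2 (0.5 equiv), t-BuOOH (3 equiv), CH2Cl2, rt
Reagents that add atoms: selenium dioxide, O=[Se]=O (oxygen carrier); tert-butyl hydroperoxide, CC(C)(C)OO (terminal oxygen source)
Why: SeO2 allylic hydroxylation (ene reaction then [2,3]-sigmatropic shift) oxidises the ring CH2 next to the methyl-bearing alkene carbon, and selenium and then oxygen are delivered on the face opposite the pseudo-axial C2 acetate and the C1 substituent, giving the (5R) alcohol trans to the side chain.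

Step 7
Reactants: 12 (1S,4R,6R)-6-[(2S,3S,5S)-5-bromo-2,6,6-trimethyl-3-(triethylsilyloxy)oxan-2-yl]-4-hydroxy-3-methylcyclohex-2-en-1-yl acetate
Product: 13 (1R,2S,4R,5R,7S,8S,10S)-10-bromo-5-hydroxy-4,8:7,11-diepoxybisabolan-2-yl acetate (target)
Conditions: Co(C36H52N2O2) [divalent cobalt complex of N,N′-bis(3,5-di-tert-butylsalicylidene)cyclohexane-1,2-diamine] (5 mol%), N-fluoro-2,4,6-trimethylpyridinium tetrafluoroborate (1.5 equiv), PhSiH3 (1.5 equiv), PhCF3, 0 °C → rt
Reagents that add atoms: none
Why: Proposed new method: a trivalent cobalt hydride (from the cobalt salen, the N-fluoropyridinium oxidant and PhSiH3) transfers a hydrogen atom to C3 of the trisubstituted alkene, the tertiary C4 radical is captured and oxidised to a tetravalent alkylcobalt (carbocation equivalent), the silyl ether oxygen O8 closes the seven-membered bridge from the only face it can reach (that of the C1 side chain, anti to the C5 hydroxyl, so C4 is R) and fluoride from BF4− removes Et3Si from the oxonium; the closest known reaction type is the cobalt-salen/N-fluoropyridinium/hydrosilane Markovnikov hydroalkoxylation of unactivated alkenes to five- to seven-membered cyclic ethers, including closures of O-protected alcohols with loss of the protecting group, which has not been shown for a transannular closure to a bridged 2-oxabicyclo[3.2.2]nonane next to a free allylic carbinol.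

## Compound list

1 | 6-methylhept-5-en-2-one | CC(=O)CCC=C(C)C | starting material
2 | (3S)-6-methyl-3-(phenylaminooxy)hept-5-en-2-one | CC(=O)[C@@H](ONc1ccccc1)CC=C(C)C | intermediate
3 | (3S)-3-hydroxy-6-methylhept-5-en-2-one | CC(=O)[C@@H](O)CC=C(C)C | intermediate
4 | 3-methylcyclohex-2-en-1-one | CC1=CC(=O)CCC1 | starting material
5 | lithium 5-methylcyclohexa-1,5-dien-1-olate (kinetic dienolate of 4) | [Li+].[O-]C1=CCCC(C)=C1 | intermediate
6 | lithium (3S)-6-methyl-2-oxohept-5-en-3-olate (lithium alkoxide of 3) | [Li+].CC(=O)[C@@H]([O-])CC=C(C)C | intermediate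
7 | (6S)-6-[(2S,3S)-2,3-dihydroxy-6-methylhept-5-en-2-yl]-3-methylcyclohex-2-en-1-one | CC1=CC(=O)[C@@H](CC1)[C@](C)(O)[C@@H](O)CC=C(C)C | intermediate
8 | (6S)-6-[(2S,3S)-2-hydroxy-6-methyl-3-(triethylsilyloxy)hept-5-en-2-yl]-3-methylcyclohex-2-en-1-one | CC1=CC(=O)[C@@H](CC1)[C@](C)(O)[C@@H](O[Si](CC)(CC)CC)CC=C(C)C | intermediate
9 | (6S)-6-[(2S,3S,5S)-5-bromo-2,6,6-trimethyl-3-(triethylsilyloxy)oxan-2-yl]-3-methylcyclohex-2-en-1-one | CC1=CC(=O)[C@@H](CC1)[C@]2(C)OC(C)(C)[C@@H](Br)C[C@@H]2O[Si](CC)(CC)CC | intermediate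
10 | lithium (1S,6R)-6-[(2S,3S,5S)-5-bromo-2,6,6-trimethyl-3-(triethylsilyloxy)oxan-2-yl]-3-methylcyclohex-2-en-1-olate | [Li+].[O-][C@H]1C=C(C)CC[C@H]1[C@]2(C)OC(C)(C)[C@@H](Br)C[C@@H]2O[Si](CC)(CC)CC | intermediate
11 | (1S,6R)-6-[(2S,3S,5S)-5-bromo-2,6,6-trimethyl-3-(triethylsilyloxy)oxan-2-yl]-3-methylcyclohex-2-en-1-yl acetate | CC(=O)O[C@H]1C=C(C)CC[C@H]1[C@]2(C)OC(C)(C)[C@@H](Br)C[C@@H]2O[Si](CC)(CC)CC | intermediate
12 | (1S,4R,6R)-6-[(2S,3S,5S)-5-bromo-2,6,6-trimethyl-3-(triethylsilyloxy)oxan-2-yl]-4-hydroxy-3-methylcyclohex-2-en-1-yl acetate | CC(=O)O[C@H]1C=C(C)[C@H](O)C[C@H]1[C@]2(C)OC(C)(C)[C@@H](Br)C[C@@H]2O[Si](CC)(CC)CC | intermediate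
13 | (1R,2S,4R,5R,7S,8S,10S)-10-bromo-5-hydroxy-4,8:7,11-diepoxybisabolan-2-yl acetate (cyclohexane bridged C1–C7–C8–O–C4, cis-fused at C7–C8 to the 3-bromo-2,2-dimethyltetrahydropyran) | CC(=O)O[C@H]1C[C@@]2(C)O[C@H]3C[C@H](Br)C(C)(C)O[C@@]3(C)[C@@H]1C[C@H]2O | target

## Totals and risk

Total step count: 7. Longest linear sequence: 7 steps (1 to 13).

Steps most likely to fail:

**Step 7 (the proposed new reaction).** The risks are participation of the C2 acetate carbonyl at C4, a 1,2-hydride shift from C5 to give the ketone, and failure of the silyl ether to close. The fallback uses known chemistry, sets out from 12 and comes back at 13. HF·pyridine in THF cleaves the silyl ether to (1S,4R,6R)-6-[(2S,3S,5S)-5-bromo-3-hydroxy-2,6,6-trimethyloxan-2-yl]-4-hydroxy-3-methylcyclohex-2-en-1-yl acetate F5. Hg(OCOCF3)2 (divalent mercury) in MeNO2 at 0 °C then effects intramolecular alkoxymercuration (anti, Markovnikov, the reaction that converts α-terpineol into the cineole skeleton), and aqueous NaCl gives the C3-chloromercurio derivative of 13 F6. NaBH4 in aqueous NaOH/THF removes mercury to give 13.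

**Step 2 (aldol).** The risks are retro-aldol or proton transfer instead of addition, and poor control of C1 if the chelated chair is not followed; C1 is the weakest stereochemical point of the route. The fallback replaces substrate control of C1 by auxiliary control, sets out from 4 (with 3) and comes back at 7. Condensation of 4 with (S)-1-amino-2-(methoxymethyl)pyrrolidine (cat. TsOH, cyclohexane, reflux) gives the SAMP hydrazone of 4 F1. LiN(i-Pr)2 in THF at −78 °C gives the lithium azaenolate of the SAMP hydrazone F2, which is added to 6 (made from 3 and LiN(SiMe3)2 at −78 °C) to give the SAMP hydrazone of 7 F3. The known facial sense of SAMP azaenolates places the electrophile on the face that gives the required C1 configuration, and chelation still sets C7. Aqueous oxalic acid/Et2O releases 7.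

**Step 4 (bromoetherification).** The risks are 5-exo closure to the tetrahydrofuran and a poor C10 ratio if the bromonium forms irreversibly on both alkene faces. The fallback sets out from 8 and comes back at 9. Hg(OCOCF3)2 in MeNO2 at 0 °C followed by aqueous KBr gives (6S)-6-[(2S,3S,5S)-5-(bromomercurio)-2,6,6-trimethyl-3-(triethylsilyloxy)oxan-2-yl]-3-methylcyclohex-2-en-1-one F4. Alkoxymercuration is reversible and Markovnikov, so the six-membered ring forms under thermodynamic control with mercury equatorial and the cyclohexenonyl group equatorial. Br2/LiBr in pyridine at 0 °C in the dark then replaces mercury by bromine with retention to give 9.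

## Further compounds

F1 | step 2 | SAMP hydrazone of 4, N-[(2S)-2-(methoxymethyl)pyrrolidin-1-yl]-3-methylcyclohex-2-en-1-imine | CC1=CC(CCC1)=NN2CCC[C@H]2COC
F2 | step 2 | lithium azaenolate of the SAMP hydrazone F1 | CC1=CC(=CCC1)N([Li])N2CCC[C@H]2COC
F3 | step 2 | SAMP hydrazone of 7 | CC1=CC(=NN2CCC[C@H]2COC)[C@@H](CC1)[C@](C)(O)[C@@H](O)CC=C(C)C
F4 | step 4 | (6S)-6-[(2S,3S,5S)-5-(bromomercurio)-2,6,6-trimethyl-3-(triethylsilyloxy)oxan-2-yl]-3-methylcyclohex-2-en-1-one | CC1=CC(=O)[C@@H](CC1)[C@]2(C)OC(C)(C)[C@@H]([Hg]Br)C[C@@H]2O[Si](CC)(CC)CC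
F5 | step 7 | (1S,4R,6R)-6-[(2S,3S,5S)-5-bromo-3-hydroxy-2,6,6-trimethyloxan-2-yl]-4-hydroxy-3-methylcyclohex-2-en-1-yl acetate | CC(=O)O[C@H]1C=C(C)[C@H](O)C[C@H]1[C@]2(C)OC(C)(C)[C@@H](Br)C[C@@H]2O
F6 | step 7 | C3-chloromercurio derivative of 13 (mercury anti to O8) | CC(=O)O[C@H]1[C@H]([Hg]Cl)[C@@]2(C)O[C@H]3C[C@H](Br)C(C)(C)O[C@@]3(C)[C@@H]1C[C@H]2O
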